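**Retrosynthetic overview**

1. Atom labels: C1 isobutyryl bridgehead, C2–C3–C4 enolised diketone bridge, C5 prenyl bridgehead, C6 CH2, C7 prenyl CH, C8 methyl/homoprenyl carbon, C9 bridging ketone; ring A = C1–C2–C3–C4–C5–C9, ring B = C1–C8–C7–C6–C5–C9.
2. The route rests on ring B: its C7–C8 edge (C8 methyl cis to the C7 side chain) is the 2E alkene of geranic acid, and its C1–C9–C5–C6 segment is a 2-silyloxy-3-prenylbutadiene.
3. Disconnections, backwards: C1–isobutyryl (bridgehead iodide, I/Mg exchange, aldehyde, oxidation); C1–C2 and C4–C5 (malonyl dichloride annulation of the C9=C5 silyl enol ether, ring A); C7 CH2–CH=CMe2 (alkyl iodide plus isobutenyl Grignard/CuI); C1–C8 and C6–C7 (enantioselective Diels–Alder, ring B).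
4. Forward ring order: ring B in step 4 (sets C7 and C8), ring A in step 8 (sets C5 and C1 under control of C7).

Key step: step 4

Assumption: geranic acid is used as the pure 2E isomer, since a 2Z contaminant would give the C8 epimer; residual Z imide is removed when 8 is purified.
Assumption: the (R,R) pybox antipode is taken to shield the Cα-Re face of the chelated imide; if the first run shows the opposite sense, the (S,S) ligand is used with nothing else changed.
Remark: the target is an enolised β-diketone and is drawn as its 4-hydroxy-2-oxo tautomer.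

**Route**

Step 1
Reactants: 1 6-methylhept-5-en-2-one
Product: 3 6-methyl-3-methylidenehept-5-en-2-one, via Mannich base 2 (not isolated)
Conditions: (CH2O)n, PhNHMe·CF3CO2H, THF, reflux
Reagents that add atoms: paraformaldehyde (as formaldehyde), C=O
Why: Acid-mediated Mannich methylenation proceeds through the more substituted enol of the methyl ketone, so the aminomethyl group enters at the CH2 carbon and β-elimination of the amine gives the α-methylene ketone, the minor terminal vinyl ketone being removed on purification.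

Step 2
Reactants: 3 6-methyl-3-methylidenehept-5-en-2-one
Product: 4 2-(triisopropylsilyloxy)-3-(3-methylbut-2-en-1-yl)buta-1,3-diene
Conditions: i-Pr3SiOTf, Et3N, CH2Cl2, 0 °C
Reagents that add atoms: triisopropylsilyl trifluoromethanesulfonate, CC(C)[Si](OS(=O)(=O)C(F)(F)F)(C(C)C)C(C)C
Why: Soft enolisation and O-silylation can only occur toward the methyl group because the other α carbon is sp2, which gives the 2-silyloxydiene with a bulky silyl group chosen to survive the Lewis acid of step 4.

Step 3
Reactants: 5 (2E)-3,7-dimethylocta-2,6-dienoic acid (geranic acid); 6 oxazolidin-2-one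
Product: 8 3-[(2E)-3,7-dimethylocta-2,6-dienoyl]oxazolidin-2-one, via geranic pivalic mixed anhydride 7 (not isolated)
Conditions: t-BuCOCl, Et3N, THF, −20 °C; then 6, LiCl, −20 °C → rt
Reagents that add atoms: none
Why: N-Acylation through the pivalic mixed anhydride with LiCl/Et3N activation avoids the acid chloride and so avoids ketene-mediated E/Z scrambling or deconjugation of the 3-methyl-2-enoyl unit.

Step 4
Reactants: 4 2-(triisopropylsilyloxy)-3-(3-methylbut-2-en-1-yl)buta-1,3-diene; 8 3-[(2E)-3,7-dimethylocta-2,6-dienoyl]oxazolidin-2-one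
Product: 9 3-{[(1S,6S)-6-methyl-3-(3-methylbut-2-en-1-yl)-6-(4-methylpent-3-en-1-yl)-4-(triisopropylsilyloxy)cyclohex-3-en-1-yl]carbonyl}oxazolidin-2-one
Conditions: FeBr3 (10 mol%), AgSbF6 (20 mol%), (R,R)-2,6-bis[4-(4-ethoxyphenyl)-4,5-dihydro-1,3-oxazol-2-yl]pyridine (12 mol%), 4 (2.5 equiv), MS 4 Å, CH2Cl2, −70 → −30 °C
Reagents that add atoms: none
Why: The cationic trivalent iron pybox complex formed from FeBr3 and AgSbF6 binds imide 8 through both carbonyl oxygens in the s-cis conformation and lowers its LUMO, after which the enol ether terminus C1 of diene 4 bonds to the β carbon (C8) and C6 to the α carbon (C7) in a concerted but asynchronous [4+2] cycloaddition. The closest known reaction type is the chiral Lewis acid catalysed Diels–Alder reaction of 2-silyloxydienes with β,β-disubstituted N-enoyloxazolidinones. Ring B closes in this single intermolecular cycloaddition as a six-membered carbocycle, the C6–C7 bond following the C1–C8 bond without a free intermediate. C8 and C7 are set relative to each other by suprafacial addition to the E alkene (C8 methyl cis to the C7 acyl group, with no endo/exo issue because both diene termini are CH2), and their absolute configuration by the ligand, which must block the Cα-Re face so that the diene adds to the Cα-Si face. The step needs regioselectivity (the silyloxy group is a stronger donor than the 3-prenyl group and places the C9 oxygen para to the C7 acyl), chemoselectivity for cycloaddition over Mukaiyama–Michael addition or desilylation (robust triisopropylsilyl group, low temperature) and enantioselectivity (two-point binding of the imide to the chiral cation).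

Step 5
Reactants: 9 Diels–Alder adduct
Product: 10 [(1S,6S)-6-methyl-3-(3-methylbut-2-en-1-yl)-6-(4-methylpent-3-en-1-yl)-4-(triisopropylsilyloxy)cyclohex-3-en-1-yl]methanol
Conditions: LiBH4, H2O (1 equiv), Et2O, 0 °C
Reagents that add atoms: none
Why: Reductive cleavage of the N-acyloxazolidinone by borohydride reduces the exocyclic carbonyl to the primary alcohol without touching the silyl enol ether or epimerising C7.

Step 6
Reactants: 10 primary alcohol
Product: 11 {[(4S,5S)-4-(iodomethyl)-5-methyl-2-(3-methylbut-2-en-1-yl)-5-(4-methylpent-3-en-1-yl)cyclohex-1-en-1-yl]oxy}triisopropylsilane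
Conditions: PPh3, imidazole, CH2Cl2, 0 °C; I2 added in portions, 0 °C → rt
Reagents that add atoms: iodine, [I][I]
Why: Appel-type iodination converts the primary alcohol into the iodide by SN2 displacement of the oxyphosphonium, with iodine added last so that no free iodine meets the silyl enol ether.

Step 7
Reactants: 11 primary iodide
Product: 12 triisopropyl{[(4S,5S)-5-methyl-2,4-bis(3-methylbut-2-en-1-yl)-5-(4-methylpent-3-en-1-yl)cyclohex-1-en-1-yl]oxy}silane
Conditions: (CH3)2C=CHMgBr (3 equiv), CuI (10 mol%), THF, −30 → 0 °C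
Reagents that add atoms: 2-methylprop-1-enylmagnesium bromide, CC(C)=C[Mg]Br
Why: Copper-catalysed cross-coupling of an alkenyl Grignard reagent with a primary alkyl iodide, through a transient magnesium isobutenylcuprate, joins the CH2 carbon to the isobutenyl carbon and completes the C7 prenyl group without touching a stereocentre.

Step 8
Reactants: 12 C7-prenyl silyl enol ether
Product: 14 4-hydroxy-8-methyl-5,7-bis(3-methylbut-2-en-1-yl)-8-(4-methylpent-3-en-1-yl)bicyclo[3.3.1]non-3-ene-2,9-dione (C1–H; C2–C4 bridge cis to C7–H and the C8 homoprenyl chain), via C5 malonyl chloride ketone 13 (not isolated)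
Conditions: ClCOCH2COCl, Et2O, −20 °C → rt; then KOH, BnEt3NCl, H2O, rt; then aq HCl
Reagents that add atoms: malonyl dichloride, O=C(Cl)CC(=O)Cl
Why: Effenberger cyclisation, in which the silyl enol ether is C-acylated at C5 by axial attack anti to the equatorial C7 prenyl, the freed C9 ketone enolises toward C1 and is C-acylated by the second acid chloride in the only geometry open to it (diaxial bridge on a chair ring B), and the basic work-up hydrolyses O-acylated material, so that C5 and C1 are set relative to C7.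

Step 9
Reactants: 14 bicyclic trione (enol form)
Product: 15 4-methoxy-8-methyl-5,7-bis(3-methylbut-2-en-1-yl)-8-(4-methylpent-3-en-1-yl)bicyclo[3.3.1]non-3-ene-2,9-dione
Conditions: Me2SO4, K2CO3, acetone, reflux
Reagents that add atoms: dimethyl sulfate, COS(=O)(=O)OC
Why: O-Methylation of the enolised β-diketone gives the vinylogous ester, both regioisomers being expected, of which the 4-methoxy isomer 15 (C1–H flanked by the C2 and C9 carbonyls) is separated and the 2-methoxy isomer is hydrolysed back to 14 and recycled.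

Step 10
Reactants: 15 4-methoxy vinylogous ester
Product: 17 4-methoxy-3-(trimethylsilyl) analogue of 15, via C3 lithio vinylogous ester 16 (not isolated)
Conditions: LiN(i-Pr)2, Me3SiCl, THF, −78 °C (in situ quench)
Reagents that add atoms: chlorotrimethylsilane, C[Si](C)(C)Cl
Why: C3–H is the most accessible acidic site of the vinylogous ester, so lithiation with in situ silylation gives the C3 vinylsilane, which blocks this position during bridgehead metalation.

Step 11
Reactants: 17 C3-silylated vinylogous ester
Product: 19 1-iodo-4-methoxy-3-(trimethylsilyl) bicyclic dione (iodine in place of C1–H), via C1 bridgehead lithium species 18 (not isolated)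
Conditions: LiN(i-Pr)2 (3 equiv), THF, −78 → −40 °C; then I2, −78 °C
Reagents that add atoms: iodine, [I][I]
Why: Bridgehead lithiation at C1, the only remaining acidic C–H and inductively activated by the C2 and C9 carbonyls, followed by iodine trapping gives the bridgehead iodide with retention because a bridgehead carbanion cannot invert.

Step 12
Reactants: 19 bridgehead iodide
Product: 21 1-(1-hydroxy-2-methylpropyl)-4-methoxy-3-(trimethylsilyl) bicyclic dione (carbinol epimers), via C1 bridgehead magnesium chloride species 20 (not isolated)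
Conditions: i-PrMgCl, THF, −78 °C; then i-PrCHO, −78 → 0 °C
Reagents that add atoms: 2-methylpropanal, CC(C)C=O
Why: Iodine–magnesium exchange of the iodide flanked by two carbonyls is fast at −78 °C and the bridgehead magnesium species adds to isobutyraldehyde in an aldol-type addition, the configuration of the new carbinol being irrelevant because it is oxidised next.

Step 13
Reactants: 21 bridgehead carbinol
Product: 22 4-methoxy-1-(2-methylpropanoyl)-3-(trimethylsilyl) bicyclic dione
Conditions: Dess–Martin periodinane, CH2Cl2, 0 °C → rt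
Reagents that add atoms: none
Why: Dess–Martin oxidation converts the hindered secondary alcohol into the bridgehead isobutyryl ketone under non-basic conditions that avoid retro-Claisen cleavage of the non-enolisable 1,3-dicarbonyl array at C1.

Step 14
Reactants: 22 C3-silylated acyl vinylogous ester
Product: 23 4-methoxy-8-methyl-5,7-bis(3-methylbut-2-en-1-yl)-8-(4-methylpent-3-en-1-yl)-1-(2-methylpropanoyl)bicyclo[3.3.1]non-3-ene-2,9-dione
Conditions: Bu4NF·3H2O, THF, 0 °C
Reagents that add atoms: none
Why: Fluoride-induced protodesilylation of the vinylsilane, assisted by the adjacent carbonyl, restores C3–H.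

Step 15
Reactants: 23 O-methyl ether of the target
Product: 24 (1R,5R,7S,8R)-4-hydroxy-8-methyl-5,7-bis(3-methylbut-2-en-1-yl)-8-(4-methylpent-3-en-1-yl)-1-(2-methylpropanoyl)bicyclo[3.3.1]non-3-ene-2,9-dione (CNP0178130.2)
Conditions: LiCl, DMSO, 120 °C; then aq HCl
Reagents that add atoms: none
Why: Krapcho-type nucleophilic demethylation, chloride attacking the O-methyl carbon of the vinylogous ester in an SN2 reaction, unmasks the enolised β-diketone without hydroxide that could trigger retro-Claisen cleavage at C1.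

**Compound list**

1 | 6-methylhept-5-en-2-one | CC(C)=CCCC(C)=O | starting material
2 | 6-methyl-3-[(N-methylanilino)methyl]hept-5-en-2-one (Mannich base, racemic) | CC(=O)C(CN(C)c1ccccc1)CC=C(C)C | intermediate (not isolated)
3 | 6-methyl-3-methylidenehept-5-en-2-one | CC(=O)C(=C)CC=C(C)C | intermediate
4 | 2-(triisopropylsilyloxy)-3-(3-methylbut-2-en-1-yl)buta-1,3-diene | C=C(O[Si](C(C)C)(C(C)C)C(C)C)C(=C)CC=C(C)C | intermediate
5 | (2E)-3,7-dimethylocta-2,6-dienoic acid (geranic acid) | CC(C)=CCC/C(C)=C/C(=O)O | starting material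
6 | oxazolidin-2-one | O=C1NCCO1 | starting material
7 | (2E)-3,7-dimethylocta-2,6-dienoic pivalic anhydride | CC(C)=CCC/C(C)=C/C(=O)OC(=O)C(C)(C)C | intermediate (not isolated)
8 | 3-[(2E)-3,7-dimethylocta-2,6-dienoyl]oxazolidin-2-one | CC(C)=CCC/C(C)=C/C(=O)N1CCOC1=O | intermediate
9 | 3-{[(1S,6S)-6-methyl-3-(3-methylbut-2-en-1-yl)-6-(4-methylpent-3-en-1-yl)-4-(triisopropylsilyloxy)cyclohex-3-en-1-yl]carbonyl}oxazolidin-2-one | CC(C)=CCC[C@]1(C)[C@@H](C(=O)N2CCOC2=O)CC(CC=C(C)C)=C(O[Si](C(C)C)(C(C)C)C(C)C)C1 | intermediate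
10 | [(1S,6S)-6-methyl-3-(3-methylbut-2-en-1-yl)-6-(4-methylpent-3-en-1-yl)-4-(triisopropylsilyloxy)cyclohex-3-en-1-yl]methanol | CC(C)=CCC[C@]1(C)[C@@H](CO)CC(CC=C(C)C)=C(O[Si](C(C)C)(C(C)C)C(C)C)C1 | intermediate
11 | {[(4S,5S)-4-(iodomethyl)-5-methyl-2-(3-methylbut-2-en-1-yl)-5-(4-methylpent-3-en-1-yl)cyclohex-1-en-1-yl]oxy}triisopropylsilane | CC(C)=CCC[C@]1(C)[C@@H](CI)CC(CC=C(C)C)=C(O[Si](C(C)C)(C(C)C)C(C)C)C1 | intermediate
12 | triisopropyl{[(4S,5S)-5-methyl-2,4-bis(3-methylbut-2-en-1-yl)-5-(4-methylpent-3-en-1-yl)cyclohex-1-en-1-yl]oxy}silane | CC(C)=CCC[C@]1(C)[C@@H](CC=C(C)C)CC(CC=C(C)C)=C(O[Si](C(C)C)(C(C)C)C(C)C)C1 | intermediate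
13 | 3-oxo-3-[ring B ketone C5-yl]propanoyl chloride (C5 quaternary, acyl chain anti to the C7 prenyl, C1 still CH2) | CC(C)=CCC[C@]1(C)[C@@H](CC=C(C)C)C[C@](CC=C(C)C)(C(=O)CC(=O)Cl)C(=O)C1 | intermediate (not isolated)
14 | 4-hydroxy-8-methyl-5,7-bis(3-methylbut-2-en-1-yl)-8-(4-methylpent-3-en-1-yl)bicyclo[3.3.1]non-3-ene-2,9-dione (configuration at C5, C7, C8 as in 24; C1–H) | CC(C)=CCC[C@]1(C)[C@@H](CC=C(C)C)C[C@@]2(CC=C(C)C)C(=O)[C@@H]1C(=O)C=C2O | intermediate
15 | 4-methoxy analogue of 14 | CC(C)=CCC[C@]1(C)[C@@H](CC=C(C)C)C[C@@]2(CC=C(C)C)C(=O)[C@@H]1C(=O)C=C2OC | intermediate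
16 | 3-lithio derivative of 15 | CC(C)=CCC[C@]1(C)[C@@H](CC=C(C)C)C[C@@]2(CC=C(C)C)C(=O)[C@@H]1C(=O)C([Li])=C2OC | intermediate (not isolated)
17 | 4-methoxy-3-(trimethylsilyl) analogue of 15 | CC(C)=CCC[C@]1(C)[C@@H](CC=C(C)C)C[C@@]2(CC=C(C)C)C(=O)[C@@H]1C(=O)C([Si](C)(C)C)=C2OC | intermediate
18 | 1-lithio derivative of 17 | CC(C)=CCC[C@]1(C)[C@@H](CC=C(C)C)C[C@@]2(CC=C(C)C)C(=O)[C@]1([Li])C(=O)C([Si](C)(C)C)=C2OC | intermediate (not isolated)
19 | 1-iodo-4-methoxy-3-(trimethylsilyl) bicyclic dione | CC(C)=CCC[C@]1(C)[C@@H](CC=C(C)C)C[C@@]2(CC=C(C)C)C(=O)[C@]1(I)C(=O)C([Si](C)(C)C)=C2OC | intermediate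
20 | 1-(chloromagnesio) derivative of 17 | CC(C)=CCC[C@]1(C)[C@@H](CC=C(C)C)C[C@@]2(CC=C(C)C)C(=O)[C@]1([Mg]Cl)C(=O)C([Si](C)(C)C)=C2OC | intermediate (not isolated)
21 | 1-(1-hydroxy-2-methylpropyl)-4-methoxy-3-(trimethylsilyl) bicyclic dione (carbinol epimers) | CC(C)=CCC[C@]1(C)[C@@H](CC=C(C)C)C[C@@]2(CC=C(C)C)C(=O)[C@]1(C(O)C(C)C)C(=O)C([Si](C)(C)C)=C2OC | intermediate
22 | 4-methoxy-1-(2-methylpropanoyl)-3-(trimethylsilyl) bicyclic dione | CC(C)=CCC[C@]1(C)[C@@H](CC=C(C)C)C[C@@]2(CC=C(C)C)C(=O)[C@]1(C(=O)C(C)C)C(=O)C([Si](C)(C)C)=C2OC | intermediate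
23 | 4-methoxy-8-methyl-5,7-bis(3-methylbut-2-en-1-yl)-8-(4-methylpent-3-en-1-yl)-1-(2-methylpropanoyl)bicyclo[3.3.1]non-3-ene-2,9-dione | CC(C)=CCC[C@]1(C)[C@@H](CC=C(C)C)C[C@@]2(CC=C(C)C)C(=O)[C@]1(C(=O)C(C)C)C(=O)C=C2OC | intermediate
24 | (1R,5R,7S,8R)-4-hydroxy-8-methyl-5,7-bis(3-methylbut-2-en-1-yl)-8-(4-methylpent-3-en-1-yl)-1-(2-methylpropanoyl)bicyclo[3.3.1]non-3-ene-2,9-dione | CC(C)=CCC[C@]1(C)[C@@H](CC=C(C)C)C[C@@]2(CC=C(C)C)C(=O)[C@]1(C(=O)C(C)C)C(=O)C=C2O | target

**Count and risks**

Total step count: 15. Longest linear sequence: 14 steps (steps 1, 2 and 4–15 from 6-methylhept-5-en-2-one); the dienophile branch is one step (step 3).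

Steps most likely to fail, in order:

Step 4. The β,β-disubstituted imide may add too slowly, so that decomposition of the diene by the cationic Lewis acid or an open-chain Mukaiyama–Michael pathway competes, or facial discrimination may be insufficient. The fallback replaces catalyst control by stoichiometric auxiliary control and keeps the same bond set. It sets out from 5: the mixed anhydride 7 acylates (4S)-4-benzyloxazolidin-2-one (t-BuCOCl, Et3N, LiCl, THF) to give (4S)-4-benzyl-3-[(2E)-3,7-dimethylocta-2,6-dienoyl]oxazolidin-2-one F1. F1 and diene 4 are combined with Me2AlCl (1.4 equiv, CH2Cl2, −78 → −30 °C); the chelated s-cis dienophile should be attacked on the Cα-Si face opposite to the benzyl group, giving the auxiliary-bearing cycloadduct F2 with the C7/C8 configuration of 9. Diastereomers can be separated at this stage, and LiBH4/H2O cleavage of the auxiliary returns to the route at 10.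

Step 8. The second acid chloride may acylate the C9 enol oxygen instead of the hindered C1, or the first acylation of the bulky silyl enol ether may be sluggish, and either erodes the formation of ring A. The fallback builds the bridge stepwise with a soft electrophile for the C1–C2 bond. It sets out from 12: Mukaiyama aldol addition to acetaldehyde (BF3·OEt2, CH2Cl2, −78 °C, same axial approach anti to the C7 prenyl) gives the C5 1-hydroxyethyl ketone F3, and Dess–Martin oxidation gives the C5 acetyl diketone F4. Kinetic deprotonation of the acetyl methyl (LiN(SiMe3)2, 2.2 equiv, THF, −78 °C), addition to CS2 and double S-methylation with MeI give the α-oxo ketene dithioacetal F5, whose only enolisable position is C1. KN(SiMe3)2 in THF then induces intramolecular conjugate addition–elimination of the C1 enolate at C2 with loss of methanethiolate, closing ring A as the bicyclic 2-(methylthio)enone F6. Hydrolysis of this vinylogous thioester (LiOH, THF/H2O, 60 °C, then acid) returns to the route at 14.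

Step 7. Substitution at the β-branched CH2–I next to the C8 quaternary centre may be slow, so that elimination, reduction or halogen–metal exchange outrun coupling. The fallback reverses polarity, making the hindered carbon the nucleophile. It sets out from 11: zinc insertion (Zn dust, LiCl, THF, 40 °C) gives the alkylzinc iodide F7, which is not isolated but coupled with 1-bromo-2-methylprop-1-ene under Pd(dppf)Cl2 catalysis (Negishi coupling, THF, 50 °C), returning to the route at 12.

**Further compounds**

F1 | step 4 | (4S)-4-benzyl-3-[(2E)-3,7-dimethylocta-2,6-dienoyl]oxazolidin-2-one | CC(C)=CCC/C(C)=C/C(=O)N1[C@@H](Cc2ccccc2)COC1=O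
F2 | step 4 | (4S)-4-benzyl-3-{[(1S,6S)-6-methyl-3-(3-methylbut-2-en-1-yl)-6-(4-methylpent-3-en-1-yl)-4-(triisopropylsilyloxy)cyclohex-3-en-1-yl]carbonyl}oxazolidin-2-one | CC(C)=CCC[C@]1(C)[C@@H](C(=O)N2[C@@H](Cc3ccccc3)COC2=O)CC(CC=C(C)C)=C(O[Si](C(C)C)(C(C)C)C(C)C)C1
F3 | step 8 | C5 (1-hydroxyethyl) ring B ketone (carbinol epimers) | CC(C)=CCC[C@]1(C)[C@@H](CC=C(C)C)C[C@](CC=C(C)C)(C(C)O)C(=O)C1
F4 | step 8 | C5 acetyl ring B diketone | CC(C)=CCC[C@]1(C)[C@@H](CC=C(C)C)C[C@](CC=C(C)C)(C(C)=O)C(=O)C1
F5 | step 8 | C5 [3,3-bis(methylthio)prop-2-enoyl] ring B ketone | CC(C)=CCC[C@]1(C)[C@@H](CC=C(C)C)C[C@](CC=C(C)C)(C(=O)C=C(SC)SC)C(=O)C1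
F6 | step 8 | 8-methyl-5,7-bis(3-methylbut-2-en-1-yl)-8-(4-methylpent-3-en-1-yl)-2-(methylthio)bicyclo[3.3.1]non-2-ene-4,9-dione | CC(C)=CCC[C@]1(C)[C@@H](CC=C(C)C)C[C@@]2(CC=C(C)C)C(=O)[C@@H]1C(SC)=CC2=O
F7 | step 7 | alkylzinc iodide from 11 | CC(C)=CCC[C@]1(C)[C@@H](C[Zn]I)CC(CC=C(C)C)=C(O[Si](C(C)C)(C(C)C)C(C)C)C1
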